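# Route to 3-hydroxy-5,6,7,8-tetramethoxy-2-(4-methoxyphenyl)-4H-chromen-4-one (16) by propargyl Claisen rearrangement and oxa-electrocyclization

## Analysis of the target

The target 16 is a flavonol: a 4H-chromen-4-one in which benzo ring A is fused to the 4-pyranone ring C (O1, C2, C3, C4, C4a, C8a), with a 4-methoxyphenyl ring B on C2 and a free enolic hydroxyl on C3. It has no stereocentre and no stereogenic double bond, so every stereocentre that appears on the way is transient and needs no control. Ring A is hexasubstituted: C5, C6, C7 and C8 carry methoxyls, C8a carries the ring oxygen O1, and C4a carries the only carbon substituent, C4. The sensitive parts are the 3-hydroxy-4-pyranone (an acidic, chelating and oxidizable enol), the very electron-rich ring A (easily oxidized towards quinones) and the 4-methoxyphenyl group, which stabilizes positive charge at C2 in any sp3 precursor. The difficulty is to assemble a penta-oxygenated benzene with one carbon placed exactly between an oxygen and a methoxyl, and then to bring C3 and C4 to their oxidation levels without damaging that ring. The strategy rests on one feature: the phenol that supplies ring A, with O1 in place and methoxyls on the future C5–C8, has a single unsubstituted ortho carbon, the future C4a. A carbon delivered intramolecularly from O1 to an ortho position can therefore only form the C4–C4a bond.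

## Retrosynthetic reasoning

**Flavonol 16 to diol 13.** Flavonol 16 is the C2–C3 enol of 3,4-dione 15, and the tautomerization is downhill because it creates the conjugated 4-pyranone. No skeletal bond is cut. The C3 hydroxyl and C4 carbonyl are read as the doubly oxidized form of a vicinal diol, so 15 is traced through ketol 14 to diol 13. This keeps the enol out of the ring-forming chemistry. The forward reaction must oxidize two adjacent secondary carbinols without cleaving the C3–C4 bond.

**Diol 13 to chromene 12.** The two C–O bonds at C3 and C4 are removed together, which leads to the C3=C4 alkene of 2H-chromene 12. This alkene is the only one in the molecule, so a syn-dihydroxylation has no competitor. Because C2, C3 and C4 all end sp2, the facial outcome is irrelevant.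

**Chromene 12 to ether 8 (key disconnection).** The C4–C4a bond is cut, and the O1–C2 bond is opened and re-attached. Read backwards, ring C opens by retro-electrocyclization to ortho-quinone methide 11, a hydrogen returns to oxygen to give allenylphenol 10, ketonization gives dienone 9, and a retro-[3,3] shift gives aryl propargyl ether 8. C4–C4a is the only carbon–carbon bond to ring A. Making it by a sigmatropic shift from O1 means the carbon can only land ortho, and only one ortho carbon is free. An intermolecular acylation of the ring would leave O1–C2 and C2–C3 to be built separately. Here, one thermal isomerization of a C20 ether forms ring C. The forward reaction has to stay pericyclic and avoid heterolysis of the 4-methoxybenzylic C–O bond.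

**Ether 8 to phenol 4 and alcohol 7.** The propargylic C–O bond (the future O1–C2) is the only bond joining the two halves. Cutting it gives phenol 4 and propargylic alcohol 7, to be joined by a Mitsunobu etherification under neutral conditions. The forward reaction must alkylate at oxygen, not at the free ortho carbon.

**Alcohol 7 to aldehyde 5 and Grignard reagent 6.** The carbinol–alkyne bond (future C2–C3) is cut. A 1,2-addition sets the benzylic oxygen and the terminal alkyne in one step.

**Phenol 4 to arene 1.** The aryl C–O bond of the future O1 is cut. The two ring hydrogens of arene 1 are equivalent, and each is ortho to a methoxyl. Lithiation to aryllithium 2, borylation to boronate 3 and oxidation therefore give 4 without any regiochemical question.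

## Alternatives that were turned down

**Alternative 1:** Carbonylative assembly of an alkynone.
- Disconnection: C4a–C4 and C4–C3 are formed together.
- Forward key step: under zerovalent palladium the aryl iodide A2 (1-iodo-2,3,4,5,6-pentamethoxybenzene) undergoes oxidative addition, inserts one carbonyl carbon and is alkynylated by the arylalkyne A3 (1-ethynyl-4-methoxybenzene). The product is alkynone A1, which holds all skeleton carbons with C4 already a ketone. Ring C would then close by demethylative 6-endo attack of an ortho-methoxyl oxygen on the iodonium-activated alkyne, giving 3-iodoflavone A4. Its iodide would then have to be exchanged for hydroxyl.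
- For: the key step is more convergent than the chosen one. The pentamethoxyphenyl ring is symmetric, so either ortho-methoxyl can close and no regiochemistry arises. C4 needs no later oxidation, whereas the chosen route must add six oxidation equivalents after ring closure. On these points it is stronger.
- Against: A2 is an iodide flanked by two methoxyls on an extremely electron-rich ring. That is a poor case for oxidative addition and for carbonyl insertion to outrun direct alkynylation. A2 must itself be made over several steps. The ring closure sacrifices a methyl group and uses an electrophilic iodine source that can also attack ring B. The C3 oxygen arrives only through a further carbon–iodine to carbon–oxygen exchange at a hindered position.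
- Comparison: the step count is no shorter, and uncertainty is spread over three steps. The chosen route offers a metal-free ring construction on a precursor with the oxygen pattern pre-set, and takes both the C3 and C4 oxygens from one alkene.

**Alternative 2:** Acylquinone oxa-Michael closure.
- Disconnection: O1–C8a.
- Forward key step: in acylquinone A6 the enol oxygen of the diketone side chain adds in conjugate fashion to the only hydrogen-bearing quinone carbon, which is activated by both the ring carbonyl and the acyl carbonyl. Tautomerization aromatizes ring A and gives the 5,8-dihydroxyflavone A5, with the C3 oxygen already present as a benzyl ether.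
- For: it forms the aryl–O1 bond by a polar step for which the substrate is strongly biased. The C3 oxygen is carried from the start, so no late oxidation of the heterocycle is needed. On that point it is stronger than the chosen route.
- Against: A6 joins an electrophilic, oxidizing quinone to an enolizable, oxidizable 1,3-dicarbonyl and an anisole. Unmasking the quinone must stop cleanly and spare the doubly activated C–H. Redox exchange between A5 and A6 can drain material. After the key step two phenols must be methylated, one of them hydrogen-bonded to C4=O, and the benzyl ether removed.
- Comparison: the sequence would be about eight or nine steps with protecting-group traffic. The chosen route enters with O1 and all four methoxyls in place from one arene and uses no protecting group.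

**Alternative 3:** Symmetric tetramethoxybenzyne insertion.
- Disconnection: O1–C8a, C4–C4a and O1–C2 in one operation.
- Forward key step: fluoride releases 3,4,5,6-tetramethoxybenzyne A8 from the ortho-silylaryl triflate A10. The carboxylate of arylpropiolic acid A9 adds through oxygen. The resulting aryl anion takes the acyl group by intramolecular transfer, and the phenoxide closes onto the ynone to give flavone A7.
- For: three bonds form in one pot, the aryne is symmetric so regiochemistry is as secure as in the chosen route, and A7 is achiral with C4 at the right oxidation level. The key step is stronger in bond economy.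
- Against: A10 needs about three steps beyond phenol 4 (ortho-halogenation, silylation with anionic silyl migration, triflation). The acyl transfer runs through a strained four-membered transition state on an aryl anion that can simply be protonated. A7 has no oxygen at C3, so a separate C3–H hydroxylation of the finished, electron-rich flavone is still required.
- Comparison: the overall step count is similar (about six). The chosen route offers a rearrangement substrate reached in three steps from catalogue materials, and introduces the C3 and C4 oxygens together at an alkene instead of at a C–H bond.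

Key step: step 4

Remark on the chemistry: the target is achiral, so every chiral intermediate is carried as a racemate. Where relative configuration matters, one enantiomer is drawn. 1,2,3,4-Tetramethoxybenzene, 4-methoxybenzaldehyde and ethynylmagnesium bromide (THF solution) are taken as purchasable.

## Steps

Step 1
Reactants: 1 1,2,3,4-tetramethoxybenzene
Product: 4 2,3,4,5-tetramethoxyphenol, via aryllithium 2 (not isolated), via aryl boronate 3 (not isolated)
Conditions: n-BuLi, TMEDA, THF, 0 °C; B(OMe)3, −78 °C → rt; AcOH, 30% aq H2O2, 0 °C → rt; aq Na2SO3 work-up under Ar
Reagents that add atoms: hydrogen peroxide, OO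
Why: Directed ortho-metalation next to a methoxyl (the two ring hydrogens of 1 are equivalent, so only one aryllithium can form), then borylation and oxidative 1,2-aryl shift from boron to oxygen; the four methoxyls are untouched and the air-sensitive phenol is used promptly.

Step 2
Reactants: 5 4-methoxybenzaldehyde; 6 ethynylmagnesium bromide
Product: 7 1-(4-methoxyphenyl)prop-2-yn-1-ol (racemic)
Conditions: THF, 0 °C → rt; then sat. aq NH4Cl
Reagents that add atoms: none
Why: 1,2-Addition of an alkynyl Grignard reagent to a non-enolizable aldehyde; the new carbinol centre is formed racemic, which is all that is needed, and a neutral work-up avoids Meyer–Schuster rearrangement.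

Step 3
Reactants: 7 1-(4-methoxyphenyl)prop-2-yn-1-ol (racemic); 4 2,3,4,5-tetramethoxyphenol
Product: 8 1-{[1-(4-methoxyphenyl)prop-2-yn-1-yl]oxy}-2,3,4,5-tetramethoxybenzene (racemic)
Conditions: PPh3, DIAD, toluene, 0 °C → rt; chromatography on Et3N-deactivated silica
Reagents that add atoms: none
Why: Mitsunobu etherification: the alcohol is activated as its alkoxyphosphonium under neutral conditions and displaced at the propargylic carbon by the phenoxide oxygen (phenol acidity is in the usable range); the non-polar solvent and low temperature keep the displacement tight and disfavour C-alkylation.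

Step 4
Reactants: 8 1-{[1-(4-methoxyphenyl)prop-2-yn-1-yl]oxy}-2,3,4,5-tetramethoxybenzene (racemic)
Product: 12 5,6,7,8-tetramethoxy-2-(4-methoxyphenyl)-2H-chromene (racemic), via allenyl dienone 9 (not isolated), via allenylphenol 10 (not isolated), via ortho-quinone methide 11 (not isolated)
Conditions: PhNEt2 (degassed, dilute), 180 °C, Ar, sealed vessel
Reagents that add atoms: none
Why: This is the thermal aryl propargyl ether Claisen rearrangement–electrocyclization cascade, the established way from aryl propargyl ethers to 2H-chromenes. A concerted [3,3] shift breaks O–C2 and joins the alkyne terminus to the one hydrogen-bearing ortho carbon (new C4–C4a), giving dienone 9, which tautomerizes to allenylphenol 10. A 1,5-hydrogen shift from the phenolic oxygen to the central allene carbon gives ortho-quinone methide 11 with the Z exocyclic alkene that the transfer geometry imposes. Ring C then closes by a thermally allowed disrotatory oxa six-electron electrocyclization of this 1-oxatriene, a pericyclic six-membered closure that re-forms O1–C2 and restores the aromaticity of ring A. C2 is created without control, as a racemate, and needs none because it becomes sp2 in 16. Regioselectivity is secured by the substrate: the other ortho carbon carries a methoxyl, so a dienone formed there cannot enolize and can only revert. Chemoselectivity for the pericyclic path over heterolysis of the 4-methoxybenzylic C–O bond is secured by the non-polar, weakly basic amine solvent, which removes traces of acid.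

Step 5
Reactants: 12 5,6,7,8-tetramethoxy-2-(4-methoxyphenyl)-2H-chromene (racemic)
Product: 13 rac-(2R,3S,4S)-5,6,7,8-tetramethoxy-2-(4-methoxyphenyl)-3,4-dihydro-2H-chromene-3,4-diol (2,3-trans-3,4-cis)
Conditions: OsO4 (cat.), NMO, acetone/H2O, 0 °C → rt; aq Na2SO3
Reagents that add atoms: osmium tetroxide, O=[Os](=O)(=O)=O (catalytic carrier of both oxygens); N-methylmorpholine N-oxide, C[N+]1([O-])CCOCC1 and water, O (net oxygen sources)
Why: Osmium-catalysed syn-dihydroxylation of the only alkene; the reagent should approach the C3=C4 face opposite the C2 aryl group, so C3–OH and C4–OH are cis to each other and trans to the aryl (substrate control from C2), and any lower selectivity is harmless because C2, C3 and C4 all end sp2.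

Step 6
Reactants: 13 rac-(2R,3S,4S)-5,6,7,8-tetramethoxy-2-(4-methoxyphenyl)-3,4-dihydro-2H-chromene-3,4-diol
Product: 16 3-hydroxy-5,6,7,8-tetramethoxy-2-(4-methoxyphenyl)-4H-chromen-4-one (target), via ketol 14 (not isolated), via 3,4-dione 15 (not isolated)
Conditions: IBX (3 equiv), DMSO, rt → 45 °C
Reagents that add atoms: none
Why: Hypervalent-iodine oxidation of a vicinal diol to the 1,2-dione, which in DMSO proceeds without glycol cleavage; the benzylic C4 carbinol should go first (ketol 14), the C3 carbinol second (dione 15), and 15 tautomerizes through its C2–H to the conjugated 3-hydroxy-4-pyranone 16, erasing all three stereocentres.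

## Compound list

1 | 1,2,3,4-tetramethoxybenzene | COc1ccc(OC)c(OC)c1OC | starting material
2 | (2,3,4,5-tetramethoxyphenyl)lithium | [Li]c1cc(OC)c(OC)c(OC)c1OC | intermediate
3 | dimethyl (2,3,4,5-tetramethoxyphenyl)boronate | COB(OC)c1cc(OC)c(OC)c(OC)c1OC | intermediate
4 | 2,3,4,5-tetramethoxyphenol | COc1cc(O)c(OC)c(OC)c1OC | intermediate
5 | 4-methoxybenzaldehyde | COc1ccc(C=O)cc1 | starting material
6 | ethynylmagnesium bromide | C#C[Mg]Br | starting material
7 | 1-(4-methoxyphenyl)prop-2-yn-1-ol (racemic) | COc1ccc(C(O)C#C)cc1 | intermediate
8 | 1-{[1-(4-methoxyphenyl)prop-2-yn-1-yl]oxy}-2,3,4,5-tetramethoxybenzene (racemic) | COc1ccc(C(C#C)Oc2cc(OC)c(OC)c(OC)c2OC)cc1 | intermediate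
9 | 2,3,4,5-tetramethoxy-6-[3-(4-methoxyphenyl)propa-1,2-dien-1-yl]cyclohexa-2,4-dien-1-one (stereoisomer mixture) | COc1ccc(C=C=CC2C(=O)C(OC)=C(OC)C(OC)=C2OC)cc1 | intermediate
10 | 2,3,4,5-tetramethoxy-6-[3-(4-methoxyphenyl)propa-1,2-dien-1-yl]phenol (racemic allene) | COc1ccc(C=C=Cc2c(O)c(OC)c(OC)c(OC)c2OC)cc1 | intermediate
11 | (6Z)-2,3,4,5-tetramethoxy-6-[3-(4-methoxyphenyl)prop-2-en-1-ylidene]cyclohexa-2,4-dien-1-one | COc1ccc(C=C/C=C2\C(=O)C(OC)=C(OC)C(OC)=C2OC)cc1 | intermediate
12 | 5,6,7,8-tetramethoxy-2-(4-methoxyphenyl)-2H-chromene (racemic) | COc1ccc(C2C=Cc3c(OC)c(OC)c(OC)c(OC)c3O2)cc1 | intermediate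
13 | rac-(2R,3S,4S)-5,6,7,8-tetramethoxy-2-(4-methoxyphenyl)-3,4-dihydro-2H-chromene-3,4-diol (one enantiomer drawn) | COc1ccc([C@@H]2[C@@H](O)[C@@H](O)c3c(OC)c(OC)c(OC)c(OC)c3O2)cc1 | intermediate
14 | rac-(2R,3R)-3-hydroxy-5,6,7,8-tetramethoxy-2-(4-methoxyphenyl)-2,3-dihydro-4H-chromen-4-one (one enantiomer drawn) | COc1ccc([C@@H]2[C@@H](O)C(=O)c3c(OC)c(OC)c(OC)c(OC)c3O2)cc1 | intermediate
15 | 5,6,7,8-tetramethoxy-2-(4-methoxyphenyl)chromane-3,4-dione (racemic) | COc1ccc(C2Oc3c(OC)c(OC)c(OC)c(OC)c3C(=O)C2=O)cc1 | intermediate
16 | 3-hydroxy-5,6,7,8-tetramethoxy-2-(4-methoxyphenyl)-4H-chromen-4-one | COc1ccc(-c2oc3c(OC)c(OC)c(OC)c(OC)c3c(=O)c2O)cc1 | target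

## Step count and least certain steps

Total step count: 6. Longest linear sequence: 5 steps (step 1 or step 2, then steps 3, 4, 5 and 6).

**Step 4 (key step).**
- What may go wrong: heterolysis of the 4-methoxybenzylic C–O bond may outrun the sigmatropic shift. The ion pair would then recombine at carbon or lose the phenol. Attack at the methoxylated ortho carbon may also divert the non-enolizable dienone into intramolecular cycloaddition.
- Fallback: set out from phenol 4 and reach the same ortho-quinone methide 11 from the other side. Phenol 4 is heated with commercial (E)-3-(4-methoxyphenyl)prop-2-enal and PhB(OH)2 (catalytic propionic acid, toluene, reflux with water removal). The boron-templated ortho-hydroxyalkylation forms C4–C4a at the only free ortho carbon and gives 5,6,7,8-tetramethoxy-4-[(E)-2-(4-methoxyphenyl)ethenyl]-2-phenyl-4H-1,3,2-benzodioxaborinine F1. On continued heating F1 fragments to 11, which electrocyclizes as before. The route is rejoined at chromene 12. The ether and its ionizable C–O bond are avoided altogether.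

**Step 3.**
- What may go wrong: ionization of the alkoxyphosphonium intermediate to the stabilized propargylic cation, followed by Friedel–Crafts-type capture at the free ortho carbon of the electron-rich phenol instead of at oxygen.
- Fallback: set out from alcohol 7 and change the activation mode to copper-catalysed propargylic substitution. Acetylation (Ac2O, Et3N, DMAP, CH2Cl2) gives 1-(4-methoxyphenyl)prop-2-yn-1-yl acetate F2. Treating F2 with phenol 4, catalytic CuI and i-Pr2NEt in MeCN at 0 °C generates a copper acetylide and from it a copper allenylidene, which the phenol oxygen attacks at the propargylic carbon. This uses the terminal alkyne that 7 already has. The route is rejoined at ether 8.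

**Step 6.**
- What may go wrong: oxidative cleavage of the C3–C4 bond in a cyclic iodine diolate, or further oxidation of the electron-rich enol once the flavonol has formed in the presence of excess oxidant.
- Fallback: set out from diol 13 and stage the oxidation with two chemoselective reagents. Activated MnO2 in CH2Cl2 oxidizes only the benzylic C4 carbinol and allows ketol 14 to be isolated. I2 and KOAc in AcOH at 90 °C then oxidize the enediol tautomer of 14 to dione 15, which enolizes. The route is rejoined at target 16. No compound outside the numbered list is made on this path (F0).

## Further compounds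

F1 | step 4 | 5,6,7,8-tetramethoxy-4-[(E)-2-(4-methoxyphenyl)ethenyl]-2-phenyl-4H-1,3,2-benzodioxaborinine (racemic) | COc1ccc(/C=C/C2OB(c3ccccc3)Oc3c(OC)c(OC)c(OC)c(OC)c23)cc1
F2 | step 3 | 1-(4-methoxyphenyl)prop-2-yn-1-yl acetate (racemic) | COc1ccc(C(OC(C)=O)C#C)cc1
F0 | step 6 | none | none
A1 | alternative 1 | 3-(4-methoxyphenyl)-1-(2,3,4,5,6-pentamethoxyphenyl)prop-2-yn-1-one | COc1ccc(C#CC(=O)c2c(OC)c(OC)c(OC)c(OC)c2OC)cc1
A2 | alternative 1 | 1-iodo-2,3,4,5,6-pentamethoxybenzene | COc1c(I)c(OC)c(OC)c(OC)c1OC
A3 | alternative 1 | 1-ethynyl-4-methoxybenzene | C#Cc1ccc(OC)cc1
A4 | alternative 1 | 3-iodo-5,6,7,8-tetramethoxy-2-(4-methoxyphenyl)-4H-chromen-4-one | COc1ccc(-c2oc3c(OC)c(OC)c(OC)c(OC)c3c(=O)c2I)cc1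
A5 | alternative 2 | 3-(benzyloxy)-5,8-dihydroxy-6,7-dimethoxy-2-(4-methoxyphenyl)-4H-chromen-4-one | COc1ccc(-c2oc3c(O)c(OC)c(OC)c(O)c3c(=O)c2OCc2ccccc2)cc1
A6 | alternative 2 | 2-[2-(benzyloxy)-3-(4-methoxyphenyl)-3-oxopropanoyl]-5,6-dimethoxycyclohexa-2,5-diene-1,4-dione (racemic) | COc1ccc(C(=O)C(OCc2ccccc2)C(=O)C2=CC(=O)C(OC)=C(OC)C2=O)cc1
A7 | alternative 3 | 5,6,7,8-tetramethoxy-2-(4-methoxyphenyl)-4H-chromen-4-one | COc1ccc(-c2cc(=O)c3c(OC)c(OC)c(OC)c(OC)c3o2)cc1
A8 | alternative 3 | 3,4,5,6-tetramethoxybenzyne (1,2-didehydro-3,4,5,6-tetramethoxybenzene) | COC1=C(OC)C(OC)=C(OC)C#C1
A9 | alternative 3 | 3-(4-methoxyphenyl)prop-2-ynoic acid | COc1ccc(C#CC(=O)O)cc1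
A10 | alternative 3 | 2,3,4,5-tetramethoxy-6-(trimethylsilyl)phenyl trifluoromethanesulfonate | COc1c(OC)c(OC)c([Si](C)(C)C)c(OS(=O)(=O)C(F)(F)F)c1OC
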